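**Retrosynthetic overview**

1. Rings: A (hydroquinone-type, OH para to its aryloxy O), B (para-phenylene), C (catechol-type) and D (meta-phenylene) are joined A–CH2CH2–B–O–C–CH2CH2–D–O–A in an 18-membered ring.
2. Feature used: on ring C the free OH sits ortho to the aryloxy oxygen from ring B and para to the benzylic CH2. This is the isodityrosine-like pattern left by phenol oxidation, so the O(ring B)–C3(ring C) bond is cut first.
3. Key disconnection: oxidative C–O phenol coupling of an open-chain bis(2,6-dihalophenol) (ring B Br2, ring C I2, ring A as methyl ether). This is the only ring-forming event; the four benzene rings are bought.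
4. Open chain: the D–O–A ether comes from SNAr. Two Wittig olefinations then attach the MOM-protected, pre-halogenated ring B and ring C aldehydes, one diimide reduction saturates both double bonds, and one acid step removes both MOM groups.
5. End game: hydrogenolysis of two Br and one I, then BBr3 on the ring A methyl ether.

Key step: step 13

Remark on the chemistry: the target SMILES has no stereocentre and no stereodescriptor. The 18-membered cyclophane is taken to be conformationally mobile, hence achiral on the laboratory time scale, so no enantiomer has to be selected. E/Z mixtures are drawn without double-bond descriptors.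

**Step 1**
Reactants: 1 2-fluoro-5-methoxybenzaldehyde; 2 methyl 3-hydroxybenzoate
Product: 3 methyl 3-(2-formyl-4-methoxyphenoxy)benzoate
Conditions: K2CO3, DMAc, 130–140 °C, N2
Reagents that add atoms: none
Why: Nucleophilic aromatic substitution (SNAr), in which the ortho-formyl group stabilises the Meisenheimer adduct, fluoride is the best leaving group for addition–elimination, and the phenoxide of 2 is the only nucleophile present.

**Step 2**
Reactants: 3 methyl 3-(2-formyl-4-methoxyphenoxy)benzoate
Product: 4 methyl 3-[2-(hydroxymethyl)-4-methoxyphenoxy]benzoate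
Conditions: NaBH4, THF–MeOH, 0 °C
Reagents that add atoms: none
Why: Chemoselective borohydride reduction, since the aryl aldehyde is reduced quickly at 0 °C while the benzoate ester is left untouched.

**Step 3**
Reactants: 4 methyl 3-[2-(hydroxymethyl)-4-methoxyphenoxy]benzoate
Product: 5 {5-methoxy-2-[3-(methoxycarbonyl)phenoxy]benzyl}triphenylphosphonium bromide
Conditions: PPh3·HBr, MeCN, reflux
Reagents that add atoms: triphenylphosphine hydrobromide, [Br-].c1ccc(cc1)[PH+](c1ccccc1)c1ccccc1
Why: Direct phosphonium salt formation from a benzylic alcohol, in which HBr activates the ortho-aryloxy-stabilised benzylic position, PPh3 captures it, and no acid-labile group is present yet.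

**Step 4**
Reactants: 6 3,5-dibromo-4-hydroxybenzaldehyde
Product: 7 3,5-dibromo-4-(methoxymethoxy)benzaldehyde
Conditions: MOMCl, iPr2NEt, CH2Cl2, 0 °C → rt
Reagents that add atoms: chloromethyl methyl ether, COCCl
Why: O-alkylation to a MOM ether, in which the acidic dibromophenol is fully deprotonated, the small and very reactive electrophile reaches the flanked oxygen, and masking the phenol keeps the aldehyde electrophilic for the olefination.

**Step 5**
Reactants: 5 phosphonium bromide of rings D–A; 7 3,5-dibromo-4-(methoxymethoxy)benzaldehyde
Product: 8 methyl 3-(2-{2-[3,5-dibromo-4-(methoxymethoxy)phenyl]ethenyl}-4-methoxyphenoxy)benzoate (E/Z mixture)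
Conditions: K2CO3, 18-crown-6 (cat.), CH2Cl2, reflux
Reagents that add atoms: none
Why: Wittig olefination under solid–liquid phase-transfer conditions, where carbonate is basic enough for a benzylic phosphonium salt yet spares ester, MOM ether and C–Br bonds, and the alkene geometry is irrelevant because step 11 saturates the bond.

**Step 6**
Reactants: 8 stilbene ester
Product: 9 [3-(2-{2-[3,5-dibromo-4-(methoxymethoxy)phenyl]ethenyl}-4-methoxyphenoxy)phenyl]methanol (E/Z mixture)
Conditions: DIBAL-H, CH2Cl2, −78 → 0 °C; aq. Rochelle salt
Reagents that add atoms: none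
Why: DIBAL-H ester reduction to the primary alcohol, which at low temperature does not touch aryl bromides, the stilbene double bond or the MOM acetal.

**Step 7**
Reactants: 9 benzylic alcohol
Product: 10 1-(bromomethyl)-3-(2-{2-[3,5-dibromo-4-(methoxymethoxy)phenyl]ethenyl}-4-methoxyphenoxy)benzene (E/Z mixture)
Conditions: CBr4, PPh3, CH2Cl2, 0 °C
Reagents that add atoms: carbon tetrabromide, BrC(Br)(Br)Br
Why: Appel bromination, which turns the benzylic alcohol into the bromide under essentially neutral conditions so that the MOM ether survives where PPh3·HBr would cleave it.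

**Step 8**
Reactants: 10 benzylic bromide
Product: 11 [3-(2-{2-[3,5-dibromo-4-(methoxymethoxy)phenyl]ethenyl}-4-methoxyphenoxy)benzyl]triphenylphosphonium bromide (E/Z mixture)
Conditions: PPh3, toluene, 100 °C
Reagents that add atoms: triphenylphosphine, c1ccc(cc1)P(c1ccccc1)c1ccccc1
Why: SN2 quaternisation of triphenylphosphine by a benzylic bromide, with the salt expected to separate from toluene.

**Step 9**
Reactants: 12 4-hydroxy-3,5-diiodobenzaldehyde
Product: 13 3,5-diiodo-4-(methoxymethoxy)benzaldehyde
Conditions: MOMCl, iPr2NEt, CH2Cl2, 0 °C → rt, dark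
Reagents that add atoms: chloromethyl methyl ether, COCCl
Why: O-alkylation to a MOM ether as in step 4; buying ring C already diiodinated removes any late electrophilic iodination in the presence of the electron-rich ring A.

**Step 10**
Reactants: 11 phosphonium bromide of rings B–A–D; 13 3,5-diiodo-4-(methoxymethoxy)benzaldehyde
Product: 14 open-chain bis-stilbene, with ring B 3,5-dibromo-4-MOMO, ring C 3,5-diiodo-4-MOMO and ring A methyl ether (mixture of E/Z isomers)
Conditions: K2CO3, 18-crown-6 (cat.), CH2Cl2, reflux, dark
Reagents that add atoms: none
Why: Wittig olefination as in step 5, where the formyl group of 13 is unhindered (the iodines are meta to it) and the mild base leaves C–I, C–Br and MOM groups intact.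

**Step 11**
Reactants: 14 open-chain bis-stilbene
Product: 15 open-chain bis(bibenzyl) bis-MOM ether, with ring B dibrominated and ring C diiodinated
Conditions: TsNHNH2 (large excess, in portions), NaOAc, DME–H2O, reflux
Reagents that add atoms: none
Why: Diimide reduction, in which diimide from acetate-buffered thermolysis of tosylhydrazide delivers H2 in a concerted way to C=C bonds only, so the C–Br and C–I bonds that palladium would cleave survive, as do the MOM ethers in the buffered medium.

**Step 12**
Reactants: 15 open-chain bis(bibenzyl) bis-MOM ether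
Product: 16 open-chain bis(dihalophenol): 2,6-dibromo-4-[2-(2-{3-[2-(4-hydroxy-3,5-diiodophenyl)ethyl]phenoxy}-5-methoxyphenyl)ethyl]phenol
Conditions: conc. HCl (cat.), MeOH–THF, 45 °C, dark
Reagents that add atoms: none
Why: Acid-catalysed acetal exchange (MOM cleavage) frees both phenols at once, helped by the good leaving-group ability of dihalophenols, while the aryl methyl ether and the diaryl ether are inert.

**Step 13**
Reactants: 16 open-chain bis(dihalophenol)
Product: 18 trihalogenated 18-membered macrocycle (ring A OMe, ring B with two Br flanking the new ether oxygen, ring C with free OH between the new aryloxy group and the remaining I), via macrocyclic 6-aryloxy-6-iodocyclohexa-2,4-dienone 17 (not isolated)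
Conditions: Tl(NO3)3·3H2O (3 equiv), THF–MeOH 4:1, ca. 1 mM, −20 → 0 °C, dark; aqueous wash, then on the crude material Zn dust, AcOH–THF, rt
Reagents that add atoms: none
Why: Thallium(III) exchanges a nitrate for the phenol of ring C, the more easily oxidised of the two dihalophenols, and two-electron collapse to thallium(I) leaves a phenoxenium-type species with positive charge on the two iodine-bearing ortho carbons and the alkylated para carbon. The phenol oxygen of ring B adds to one C–I carbon to give dienone 17, from which zinc in acetic acid removes the geminal iodine as iodide with rearomatisation to the free ring C phenol, and the same reduction returns any para-methoxy dienone formed by methanol capture to the phenol. The closest known reaction type is the thallium(III) nitrate (or anodic) oxidative macrocyclisation of bis(2,6-dihalophenols) to isodityrosine-type diaryl ethers. The 18-membered ring closes end to end by intramolecular attack of an oxygen nucleophile on an electrophilic ring carbon (C–O macroetherification) under high dilution. The sp3 carbon of 17 forms as a racemate and disappears on rearomatisation, so no stereocentre remains. The step needs the right direction (ring B oxygen onto ring C, secured by iodine on ring C giving the lower oxidation potential and the better ipso leaving group against bromine on ring B), C–O instead of C–C coupling (all ortho and para positions of both phenols are blocked) and no site ambiguity (the two C–I carbons of ring C are equivalent, and ring A as a methyl ether cannot bind thallium).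

**Step 14**
Reactants: 18 trihalogenated macrocycle
Product: 19 halogen-free macrocycle, ring A methyl ether, ring C free phenol
Conditions: H2 (1 atm), 10% Pd/C, NaOAc, MeOH–EtOAc, rt
Reagents that add atoms: none
Why: Catalytic hydrogenolysis (hydrodehalogenation) of the aryl C–I and C–Br bonds over palladium, with acetate trapping HX, while the diaryl ethers, the saturated bridges and the methyl ether are inert.

**Step 15**
Reactants: 19 macrocyclic methyl ether
Product: 20 target CNP0135015.0
Conditions: BBr3 (excess), CH2Cl2, −78 °C → rt; H2O
Reagents that add atoms: none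
Why: Lewis-acid aryl methyl ether cleavage with BBr3, in which boron binds the methoxy oxygen and bromide attacks the methyl carbon by SN2, whereas the diaryl ether oxygens carry no sp3 carbon and survive.

**Compound list**

1 | 2-fluoro-5-methoxybenzaldehyde | COc1ccc(F)c(C=O)c1 | starting material
2 | methyl 3-hydroxybenzoate | COC(=O)c1cccc(O)c1 | starting material
3 | methyl 3-(2-formyl-4-methoxyphenoxy)benzoate | COC(=O)c1cccc(Oc2ccc(OC)cc2C=O)c1 | intermediate
4 | methyl 3-[2-(hydroxymethyl)-4-methoxyphenoxy]benzoate | COC(=O)c1cccc(Oc2ccc(OC)cc2CO)c1 | intermediate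
5 | {5-methoxy-2-[3-(methoxycarbonyl)phenoxy]benzyl}triphenylphosphonium bromide | COC(=O)c1cccc(Oc2ccc(OC)cc2C[P+](c2ccccc2)(c2ccccc2)c2ccccc2)c1.[Br-] | intermediate
6 | 3,5-dibromo-4-hydroxybenzaldehyde | O=Cc1cc(Br)c(O)c(Br)c1 | starting material
7 | 3,5-dibromo-4-(methoxymethoxy)benzaldehyde | COCOc1c(Br)cc(C=O)cc1Br | intermediate
8 | stilbene ester, rings B–A–D (E/Z mixture) | COCOc1c(Br)cc(C=Cc2cc(OC)ccc2Oc2cccc(c2)C(=O)OC)cc1Br | intermediate
9 | stilbene benzylic alcohol (E/Z mixture) | COCOc1c(Br)cc(C=Cc2cc(OC)ccc2Oc2cccc(CO)c2)cc1Br | intermediate
10 | stilbene benzylic bromide (E/Z mixture) | COCOc1c(Br)cc(C=Cc2cc(OC)ccc2Oc2cccc(CBr)c2)cc1Br | intermediate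
11 | stilbene phosphonium bromide (E/Z mixture) | COCOc1c(Br)cc(C=Cc2cc(OC)ccc2Oc2cccc(C[P+](c3ccccc3)(c3ccccc3)c3ccccc3)c2)cc1Br.[Br-] | intermediate
12 | 4-hydroxy-3,5-diiodobenzaldehyde | O=Cc1cc(I)c(O)c(I)c1 | starting material
13 | 3,5-diiodo-4-(methoxymethoxy)benzaldehyde | COCOc1c(I)cc(C=O)cc1I | intermediate
14 | open-chain bis-stilbene bis-MOM ether (E/Z isomers) | COCOc1c(Br)cc(C=Cc2cc(OC)ccc2Oc2cccc(C=Cc3cc(I)c(OCOC)c(I)c3)c2)cc1Br | intermediate
15 | open-chain bis(bibenzyl) bis-MOM ether | COCOc1c(Br)cc(CCc2cc(OC)ccc2Oc2cccc(CCc3cc(I)c(OCOC)c(I)c3)c2)cc1Br | intermediate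
16 | open-chain bis(dihalophenol), key-step precursor | COc1ccc(Oc2cccc(CCc3cc(I)c(O)c(I)c3)c2)c(CCc2cc(Br)c(O)c(Br)c2)c1 | intermediate
17 | macrocyclic 6-aryloxy-6-iodocyclohexa-2,4-dienone (racemic, not isolated) | COc1ccc2c(c1)CCc1cc(Br)c(c(Br)c1)OC1(I)C=C(C=C(I)C1=O)CCc1cccc(c1)O2 | intermediate
18 | trihalogenated 18-membered macrocycle, key-step product | COc1ccc2c(c1)CCc1cc(Br)c(c(Br)c1)Oc1cc(cc(I)c1O)CCc1cccc(c1)O2 | intermediate
19 | halogen-free macrocyclic methyl ether | COc1ccc2c(c1)CCc1ccc(cc1)Oc1cc(ccc1O)CCc1cccc(c1)O2 | intermediate
20 | CNP0135015.0 | Oc1ccc2c(c1)CCc1ccc(cc1)Oc1cc(ccc1O)CCc1cccc(c1)O2 | target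

**Step count**

Total step count: 15.
Longest linear sequence: 13 steps (steps 1, 2, 3, 5, 6, 7, 8, 10, 11, 12, 13, 14 and 15).

**Steps most likely to fail**

**Step 13 (key step).**
- What may go wrong: intermolecular coupling to oligomers may occur despite dilution. Methanol may capture oxidised ring C faster than the hindered ring B oxygen does. The electron-rich ring A may also lose electrons in competition.
- Fallback: the same O(ring B)–C3(ring C) bond is closed by an intramolecular Ullmann ether synthesis. This needs a halogen-free ring B phenol and a ring C bromide next to a methyl ether.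
- The fallback sets out from 5. Wittig reaction with purchased 4-(methoxymethoxy)benzaldehyde under the conditions of step 5 should give the stilbene ester F1.
- DIBAL-H then gives the benzylic alcohol F2, CBr4/PPh3 the benzylic bromide F3, and PPh3 the phosphonium bromide F4.
- A second Wittig reaction with purchased 3-bromo-4-methoxybenzaldehyde gives the bromo bis-stilbene F5. Diimide as in step 11 gives the bromo bis(bibenzyl) MOM ether F6, and HCl in MeOH gives the open-chain bromo phenol F7.
- CuI, N,N-dimethylglycine and Cs2CO3 in dioxane at 100 °C, with slow addition of the substrate, should close the ring to the macrocyclic dimethyl ether F8.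
- BBr3 cleaves both methyl ethers, so the fallback comes back to the route at 20.

**Step 11.**
- What may go wrong: the two conjugated, partly E-configured double bonds may be saturated incompletely, because diimide disproportionates faster than it reduces stilbenes. The C–I bonds may erode during the long reflux that this forces.
- Fallback: ring C is brought in without iodine, so the reduction can be a catalytic hydrogenation that tolerates aryl bromides, and iodine enters last.
- The fallback sets out from 11. Wittig reaction with purchased 4-(methoxymethoxy)benzaldehyde gives the iodine-free bis-stilbene F9.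
- H2 (3–4 bar) over sulfided 5% Pt/C in EtOAc gives the iodine-free bis(bibenzyl) bis-MOM ether F10, and HCl in MeOH gives the dibromo bisphenol F11.
- I2/KI in aqueous methylamine–MeOH at 0 °C iodinates only phenoxide rings with free ortho positions. Only ring C qualifies, because ring B is blocked by bromine and ring A is an ether. The fallback comes back to the route at 16.

**Step 1.**
- What may go wrong: fluoride displacement may be sluggish, because the methoxy group para to fluorine feeds electron density into the carbon under attack. At the temperature then required, the ester may be cleaved and the aldehyde degraded.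
- Fallback: copper catalysis replaces addition–elimination and does not depend on ring activation.
- The fallback sets out from 2, which is coupled with purchased 2-bromo-5-methoxybenzaldehyde in an Ullmann-type ether synthesis (CuI, N,N-dimethylglycine, Cs2CO3, dioxane, 90 °C). It comes back to the route at 3.

**Further compounds**

F1 | step 13 | methyl 3-(4-methoxy-2-{2-[4-(methoxymethoxy)phenyl]ethenyl}phenoxy)benzoate (E/Z) | COCOc1ccc(C=Cc2cc(OC)ccc2Oc2cccc(c2)C(=O)OC)cc1
F2 | step 13 | corresponding benzylic alcohol (E/Z) | COCOc1ccc(C=Cc2cc(OC)ccc2Oc2cccc(CO)c2)cc1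
F3 | step 13 | corresponding benzylic bromide (E/Z) | COCOc1ccc(C=Cc2cc(OC)ccc2Oc2cccc(CBr)c2)cc1
F4 | step 13 | corresponding triphenylphosphonium bromide (E/Z) | COCOc1ccc(C=Cc2cc(OC)ccc2Oc2cccc(C[P+](c3ccccc3)(c3ccccc3)c3ccccc3)c2)cc1.[Br-]
F5 | step 13 | bromo bis-stilbene, ring C 3-bromo-4-methoxyphenyl (E/Z isomers) | COCOc1ccc(C=Cc2cc(OC)ccc2Oc2cccc(C=Cc3ccc(OC)c(Br)c3)c2)cc1
F6 | step 13 | bromo bis(bibenzyl) MOM ether | COCOc1ccc(CCc2cc(OC)ccc2Oc2cccc(CCc3ccc(OC)c(Br)c3)c2)cc1
F7 | step 13 | open-chain bromo phenol | Oc1ccc(CCc2cc(OC)ccc2Oc2cccc(CCc3ccc(OC)c(Br)c3)c2)cc1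
F8 | step 13 | macrocyclic dimethyl ether | COc1ccc2c(c1)CCc1ccc(cc1)Oc1cc(ccc1OC)CCc1cccc(c1)O2
F9 | step 11 | iodine-free bis-stilbene bis-MOM ether (E/Z isomers) | COCOc1c(Br)cc(C=Cc2cc(OC)ccc2Oc2cccc(C=Cc3ccc(OCOC)cc3)c2)cc1Br
F10 | step 11 | iodine-free bis(bibenzyl) bis-MOM ether | COCOc1c(Br)cc(CCc2cc(OC)ccc2Oc2cccc(CCc3ccc(OCOC)cc3)c2)cc1Br
F11 | step 11 | dibromo bisphenol | COc1ccc(Oc2cccc(CCc3ccc(O)cc3)c2)c(CCc2cc(Br)c(O)c(Br)c2)c1
F0 | step 1 | none | none
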